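**Retrosynthetic overview**
- The target comes from its bis(O-benzyl) ether by hydrogenolysis; the two CH2OH groups come from two carboxamides by N-Boc activation and hydride cleavage.
- Key disconnection: both aryl–C2/C5 bonds are made at once by a twofold palladium-catalysed, amide-directed C(sp3)–H arylation of a C2-symmetric trans-tetrahydrofuran-3,4-dicarboxamide with an aryl iodide (sets 2,3-cis and 4,5-cis).
- The tetrahydrofuran is the only ring that is built, and it is built first: double alkylation of the dienolate of dimenthyl succinate with bis(chloromethyl) ether (sets C3/C4, trans).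
- Small starting materials: catechol (aryl iodide), succinic anhydride (C3/C4 and both CH2OH carbons), 1,3,5-trioxane (C2, C5, ring oxygen).

Assumption: the menthyl-controlled face selectivity of the succinate dienolate is taken to be the same as in its known ring-forming dialkylations, giving the (3R,4R) diester with (−)-menthol; if it proved opposite, (+)-menthol would be used in step 4.

**Route**

Step 1
Reactants: 1 catechol
Product: 2 guaiacol (2-methoxyphenol)
Conditions: MeI (0.9 equiv), K2CO3 (1.0 equiv), acetone, reflux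
Reagents that add atoms: iodomethane, CI
Why: Williamson ether synthesis; with MeI as the limiting reagent the reaction stops mainly at the monoether, and unreacted catechol is washed out with water.

Step 2
Reactants: 2 guaiacol
Product: 3 4-iodo-2-methoxyphenol
Conditions: NIS (1.0 equiv), TsOH·H2O (10 mol%), MeCN, 0 °C to rt
Reagents that add atoms: N-iodosuccinimide, O=C1CCC(=O)N1I
Why: Electrophilic aromatic iodination; the free hydroxyl is the stronger para director, so iodine enters para to OH.

Step 3
Reactants: 3 4-iodo-2-methoxyphenol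
Product: 4 1-(benzyloxy)-4-iodo-2-methoxybenzene
Conditions: BnBr, K2CO3, DMF, rt
Reagents that add atoms: benzyl bromide, BrCc1ccccc1
Why: Williamson O-benzylation; the benzyl ether survives the C–H arylation, Boc activation and hydride steps.

Step 4
Reactants: 5 succinic anhydride
Product: 6 bis[(1R,2S,5R)-menthyl] succinate
Conditions: (−)-menthol (2.1 equiv), TsOH·H2O (5 mol%), toluene, reflux, Dean–Stark trap
Reagents that add atoms: (1R,2S,5R)-(−)-menthol, O[C@@H]1C[C@H](C)CC[C@H]1C(C)C
Why: Anhydride opening followed by Fischer esterification with azeotropic removal of water installs the two chiral auxiliaries.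

Step 5
Reactants: 7 1,3,5-trioxane
Product: 8 bis(chloromethyl) ether
Conditions: conc. aq. HCl, ClSO3H (excess, added dropwise), 0–10 °C, then rt; overall 2 trioxane + 3 HCl + 3 ClSO3H → 3 ClCH2OCH2Cl + 3 H2SO4; organic layer separated, washed with ice-water, dried, used as a titrated solution (potent carcinogen, closed system)
Reagents that add atoms: hydrogen chloride, Cl; chlorosulfonic acid, O=S(=O)(O)Cl
Why: α-Chloro ether formation: strong acid cracks trioxane to formaldehyde units, two chloromethanol units condense to the bis(α-chloro) ether, and chlorosulfonic acid takes up the water formed while returning HCl, so the two chlorines of 8 come from HCl and ClSO3H and both carbons from trioxane.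

Step 6
Reactants: 6 bis[(1R,2S,5R)-menthyl] succinate; 8 bis(chloromethyl) ether
Product: 10 bis[(1R,2S,5R)-menthyl] (3R,4R)-tetrahydrofuran-3,4-dicarboxylate, via dilithium dienolate 9 (not isolated)
Conditions: lithium 2,2,6,6-tetramethylpiperidide (2.3 equiv), THF, −78 °C; then 8 (1.05 equiv), −78 to −20 °C
Reagents that add atoms: none
Why: Auxiliary-controlled double enolate C-alkylation (intermolecular, then 5-exo-tet ring closure); the menthyl groups shield the same face of both enolate halves, so the two new stereocentres form trans and (3R,4R), as in the known cyclopropanation of this dienolate with bromochloromethane.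

Step 7
Reactants: 10 bis[(1R,2S,5R)-menthyl] (3R,4R)-tetrahydrofuran-3,4-dicarboxylate
Product: 11 (3R,4R)-N3,N4-di(quinolin-8-yl)tetrahydrofuran-3,4-dicarboxamide
Conditions: 8-aminoquinoline (3 equiv), AlMe3 (3 equiv), toluene, 0 °C then 100 °C
Reagents that add atoms: 8-aminoquinoline, Nc1cccc2cccnc12
Why: Weinreb-type aminolysis of the esters by the dimethylaluminium amide is non-basic, so the α-stereocentres are kept while both bidentate directing groups are installed.

Step 8
Reactants: 11 (3R,4R)-N3,N4-di(quinolin-8-yl)tetrahydrofuran-3,4-dicarboxamide; 4 1-(benzyloxy)-4-iodo-2-methoxybenzene (6 equiv)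
Product: 13 (2S,3R,4R,5S)-2,5-bis[4-(benzyloxy)-3-methoxyphenyl]-N3,N4-di(quinolin-8-yl)tetrahydrofuran-3,4-dicarboxamide, via monoarylated diamide 12 (not isolated)
Conditions: Pd(OAc)2 (20 mol%), AgOAc (4.4 equiv), (BnO)2PO2H (40 mol%), t-AmylOH, 110 °C, 36 h
Reagents that add atoms: none
Why: Proposed new method: a twofold amide-directed arylation of both O–CH2 C(sp3)–H bonds of a C2-symmetric trans-tetrahydrofuran-3,4-dicarboxamide in one operation (directed C–H arylation by concerted metalation–deprotonation, Daugulis type); each deprotonated 8-aminoquinoline amide binds divalent palladium as an N,N-chelate, carboxylate-assisted metalation is expected to reach only the hydrogen cis to that amide on the neighbouring O–CH2 (cis-fused five-membered palladacycle; the tertiary methine C–H on the other side is not expected to be cleaved), oxidative addition of 4 gives a tetravalent arylpalladium species and C–C reductive elimination goes with retention, so each aryl is delivered cis to its neighbouring carboxamide while AgOAc removes iodide; because the two amides are trans the two arylations occur on opposite faces and the fixed (3R,4R) centres dictate (2S,5S), giving the 2,3-cis/3,4-trans/4,5-cis array; closest known reaction type: the 8-aminoquinoline-directed cis-selective β-methylene arylation of cyclic carboxamides with aryl iodides under Pd(OAc)2/AgOAc, which to my knowledge has not been shown as a twofold α-oxy arylation of a 3,4-dicarboxamide.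

Step 9
Reactants: 13 (2S,3R,4R,5S)-2,5-bis[4-(benzyloxy)-3-methoxyphenyl]-N3,N4-di(quinolin-8-yl)tetrahydrofuran-3,4-dicarboxamide
Product: 14 di-tert-butyl {[(2S,3R,4R,5S)-2,5-bis[4-(benzyloxy)-3-methoxyphenyl]tetrahydrofuran-3,4-diyl]dicarbonyl}bis[(quinolin-8-yl)carbamate]
Conditions: Boc2O (6 equiv), DMAP (2 equiv), MeCN, 60 °C
Reagents that add atoms: di-tert-butyl dicarbonate, CC(C)(C)OC(=O)OC(=O)OC(C)(C)C
Why: N-acylation of the secondary amides (Boc activation) twists the amide bonds and turns the aminoquinoline into a leaving group.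

Step 10
Reactants: 14 di-tert-butyl {[(2S,3R,4R,5S)-2,5-bis[4-(benzyloxy)-3-methoxyphenyl]tetrahydrofuran-3,4-diyl]dicarbonyl}bis[(quinolin-8-yl)carbamate]
Product: 15 [(2S,3S,4S,5S)-2,5-bis[4-(benzyloxy)-3-methoxyphenyl]tetrahydrofuran-3,4-diyl]dimethanol
Conditions: LiBH4 (8 equiv), THF/MeOH (20:1), 0 °C to rt
Reagents that add atoms: none
Why: Reductive cleavage of the activated N-acyl carbamates; hydride adds to the acyl carbonyl, the carbamate anion leaves and the aldehyde is reduced at once, so C3/C4 are not epimerised (the descriptors change from R to S only through CIP priorities).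

Step 11
Reactants: 15 [(2S,3S,4S,5S)-2,5-bis[4-(benzyloxy)-3-methoxyphenyl]tetrahydrofuran-3,4-diyl]dimethanol
Product: 16 [(2S,3S,4S,5S)-2,5-bis(4-hydroxy-3-methoxyphenyl)tetrahydrofuran-3,4-diyl]dimethanol (Eduesmine)
Conditions: H2 (1 atm), Pd/C (10 wt%), EtOAc/MeOH, rt, stopped at full conversion
Reagents that add atoms: none
Why: Hydrogenolysis of the two aryl benzyl ethers under neutral conditions; no stereocentre is touched and short exposure should spare the cyclic dibenzylic ether.

**Compound list**

1 | catechol (benzene-1,2-diol) | Oc1ccccc1O | starting material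
2 | guaiacol (2-methoxyphenol) | COc1ccccc1O | intermediate
3 | 4-iodo-2-methoxyphenol | COc1cc(I)ccc1O | intermediate
4 | 1-(benzyloxy)-4-iodo-2-methoxybenzene | COc1cc(I)ccc1OCc1ccccc1 | intermediate
5 | succinic anhydride | O=C1CCC(=O)O1 | starting material
6 | bis[(1R,2S,5R)-menthyl] succinate | O=C(CCC(=O)O[C@@H]1C[C@H](C)CC[C@H]1C(C)C)O[C@@H]1C[C@H](C)CC[C@H]1C(C)C | intermediate
7 | 1,3,5-trioxane (cyclic trimer of formaldehyde) | C1OCOCO1 | starting material
8 | bis(chloromethyl) ether | ClCOCCl | intermediate
9 | dilithium 1,4-bis[(1R,2S,5R)-menthyloxy]buta-1,3-diene-1,4-diolate (dienolate of 6, not isolated) | [Li+].[Li+].[O-]C(O[C@@H]1C[C@H](C)CC[C@H]1C(C)C)=CC=C([O-])O[C@@H]1C[C@H](C)CC[C@H]1C(C)C | intermediate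
10 | bis[(1R,2S,5R)-menthyl] (3R,4R)-tetrahydrofuran-3,4-dicarboxylate | O=C(O[C@@H]1C[C@H](C)CC[C@H]1C(C)C)[C@H]1COC[C@@H]1C(=O)O[C@@H]1C[C@H](C)CC[C@H]1C(C)C | intermediate
11 | (3R,4R)-N3,N4-di(quinolin-8-yl)tetrahydrofuran-3,4-dicarboxamide | O=C(Nc1cccc2cccnc12)[C@H]1COC[C@@H]1C(=O)Nc1cccc2cccnc12 | intermediate
12 | (2S,3R,4R)-2-[4-(benzyloxy)-3-methoxyphenyl]-N3,N4-di(quinolin-8-yl)tetrahydrofuran-3,4-dicarboxamide (aryl cis to the C3 amide, not isolated) | COc1cc([C@H]2OC[C@H](C(=O)Nc3cccc4cccnc34)[C@H]2C(=O)Nc2cccc3cccnc23)ccc1OCc1ccccc1 | intermediate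
13 | (2S,3R,4R,5S)-2,5-bis[4-(benzyloxy)-3-methoxyphenyl]-N3,N4-di(quinolin-8-yl)tetrahydrofuran-3,4-dicarboxamide (2,3-cis, 3,4-trans, 4,5-cis) | COc1cc([C@H]2O[C@H](c3ccc(OCc4ccccc4)c(OC)c3)[C@H](C(=O)Nc3cccc4cccnc34)[C@H]2C(=O)Nc2cccc3cccnc23)ccc1OCc1ccccc1 | intermediate
14 | di-tert-butyl {[(2S,3R,4R,5S)-2,5-bis[4-(benzyloxy)-3-methoxyphenyl]tetrahydrofuran-3,4-diyl]dicarbonyl}bis[(quinolin-8-yl)carbamate] | COc1cc([C@H]2O[C@H](c3ccc(OCc4ccccc4)c(OC)c3)[C@H](C(=O)N(C(=O)OC(C)(C)C)c3cccc4cccnc34)[C@H]2C(=O)N(C(=O)OC(C)(C)C)c2cccc3cccnc23)ccc1OCc1ccccc1 | intermediate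
15 | [(2S,3S,4S,5S)-2,5-bis[4-(benzyloxy)-3-methoxyphenyl]tetrahydrofuran-3,4-diyl]dimethanol | COc1cc([C@H]2O[C@H](c3ccc(OCc4ccccc4)c(OC)c3)[C@H](CO)[C@H]2CO)ccc1OCc1ccccc1 | intermediate
16 | [(2S,3S,4S,5S)-2,5-bis(4-hydroxy-3-methoxyphenyl)tetrahydrofuran-3,4-diyl]dimethanol (Eduesmine) | COc1cc([C@H]2O[C@H](c3ccc(O)c(OC)c3)[C@H](CO)[C@H]2CO)ccc1O | target

**Step count and risks**

Total step count: 11.
Longest linear sequence: 7 steps (steps 1, 2, 3, 8, 9, 10, 11; the branches from 5 and from 7 are equally long).

The three steps most likely to fail: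

Step 8 (the proposed new step). The electron-rich O–CH2 bonds may metalate slowly, the substrate may hold palladium as an N4 bis(amidoquinoline) chelate, and the reaction may stop at 12.

Step 6. The very reactive bis-electrophile may oligomerise or O-alkylate the dienolate, and the face selectivity may be lower than with bromochloromethane. The fallback builds the ring by (3+2) cycloaddition instead of alkylation; it sets out from 7 and comes back at 10. 1,3,5-Trioxane 7, (trimethylsilyl)methanol and HCl (gas) give chloromethyl (trimethylsilyl)methyl ether F1. CsF (MeCN, rt) triggers 1,3-elimination, and the carbonyl ylide so released adds stereospecifically across bis[(1R,2S,5R)-menthyl] fumarate F2 (from fumaric acid and (−)-menthol, TsOH, toluene, reflux). The trans diester forms as 10 together with its diastereomer bis[(1R,2S,5R)-menthyl] (3S,4S)-tetrahydrofuran-3,4-dicarboxylate F3, from which 10 is separated by crystallisation or chromatography.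

Step 10. Hydride may attack the carbamate carbonyl (returning 13), or the aldehyde stage may epimerise next to the cis aryl groups. The fallback hydrolyses first and reduces afterwards; it sets out from 14 and comes back at 15. LiOH/H2O2 (THF/H2O, 0 °C) cleaves both N-Boc amides to (2S,3R,4R,5S)-2,5-bis[4-(benzyloxy)-3-methoxyphenyl]tetrahydrofuran-3,4-dicarboxylic acid F4, and BH3·THF (0 °C to rt) reduces the diacid to 15.

Further compounds
F1 | step 6 | chloromethyl (trimethylsilyl)methyl ether | C[Si](C)(C)COCCl
F2 | step 6 | bis[(1R,2S,5R)-menthyl] fumarate | O=C(/C=C/C(=O)O[C@@H]1C[C@H](C)CC[C@H]1C(C)C)O[C@@H]1C[C@H](C)CC[C@H]1C(C)C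
F3 | step 6 | bis[(1R,2S,5R)-menthyl] (3S,4S)-tetrahydrofuran-3,4-dicarboxylate | O=C(O[C@@H]1C[C@H](C)CC[C@H]1C(C)C)[C@@H]1COC[C@H]1C(=O)O[C@@H]1C[C@H](C)CC[C@H]1C(C)C
F4 | step 10 | (2S,3R,4R,5S)-2,5-bis[4-(benzyloxy)-3-methoxyphenyl]tetrahydrofuran-3,4-dicarboxylic acid | COc1cc([C@H]2O[C@H](c3ccc(OCc4ccccc4)c(OC)c3)[C@H](C(=O)O)[C@H]2C(=O)O)ccc1OCc1ccccc1
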